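What is left over in these runs is the gap: the percent of the Z charged that stands neither as Z nor as Q. In the north run it grows from 2.60% at 10.0 s to 36.3% at 90.0 s, so it is small while Q is small. I treat it as a correction to the main line, Z to Q on X, and I assume that one Z and one Q leave together, so that the gap grows as 2·kp·[Z][Q].

| flask | Z | X | remark | time |
|---|---|---|---|---|
| east | 0.034 M | 0.1 mol% | run made earlier |  |
| north | 0.075 M | 0.1 mol% | run made earlier |  |
| south | 0.050 M | 0.05 mol% | run made earlier |  |
| flask | 0.050 M | 0.1 mol% |  | 2.5 min |

- east (time / s: Q / %, Z / %): 25.0: 20.4, 77.5; 50.0: 33.4, 57.0; 60.0: 38.9, 49.8; 90.0: 49.1, 33.1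
- north (time / s: Q / %, Z / %): 10.0: 14.0, 83.4; 15.0: 19.9, 78.3; 40.0: 37.0, 45.2; 90.0: 51.9, 11.8
- south (time / s: Q / %, Z / %): 25.0: 13.6, 84.1; 50.0: 20.9, 67.4; 60.0: 25.8, 61.8; 90.0: 31.9, 44.7

(scatter of a reading: 1 percentage point)

- amount of Q in percent of the Z charged, at 15 s, 50 s, 1.5 min and 2.5 min

- the numbers in the tables scatter by 1 percentage point (one standard deviation)

First setting, the charge of Z: by hand, the pair term grows with [Z][Q], so I take the north run, whose charge of Z is larger than in the other runs. Its last two readings give

kp = gap rise per second / ([Z]₀ × sum of z·q at both readings) = 0.216 M⁻¹ s⁻¹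

where z and q are the fractions of the charge. This kp is the pair constant, a reading with the scatter of its readings.

Second setting, the loading of X: by hand, X stands nowhere in the pair term, so kp should carry over to the south run at 0.05 mol%. There it gives a gap rise from 50.0 s to 90.0 s of 12.2%, and the readings show 11.7%. The early south reading, scaled to the flask's loading, gives the main rate per Z:

km = 0.0118 s⁻¹

Third setting, the time: at the forecast's Q of 49% at 1.5 min, the pair term takes each Z at

sq = kp·[Z]₀·q = 0.00529 s⁻¹

So my estimate of the selectivity factor of the flask at 1.5 min is 2.23, with the main line faster. Each Z lost then nets 0.382 Q, and my reckoning puts Q at 54.3% at 2.5 min.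

The forecast gives 15%, 37%, 49% and 52%, saying “Q is near a plateau of about 52%”, and its last value is lower than my end value.

The flask gives 16.5%, 39.3%, 51.4% and 58.2%, and the gap is D, which holds two.

    Z + Q → D (k = 0.203 M⁻¹ s⁻¹)
    Z + X → Q + X, rate k2*[Z]*[X]/(1 + ([Z]/Km2) + ([Q]/Kp2)) (0.0726 M, 0.0658 M, k = 440 M⁻¹ s⁻¹)

At 0.623 min the flask makes Q 4.01 times faster than it uses it, and at 2.50 min still 2.50 times faster, so Q is rising there. Reckoned with my scattered reading kp, as an estimate, that Q takes each Z at about 0.00628 s⁻¹. With the ratio of 2.50, each Z then nets 0.429 Q, so the 6.5% of Z left is worth about 2.78% more, and at 25.0 min the flask holds 61.0% Q.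

The earlier runs and the new flask are calculated for substances that don't exist; scatter was added.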